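**Assumptions.** The target has no stereocentre and no configurationally stable axis, so it is achiral and "single enantiomer" needs no stereocontrol. Aluminium phenoxide and lithium enolate forms are counted with the neutral compound they give on work-up. The Friedel–Crafts regiochemistry in step 1 rests on the known behaviour of the acetyl analogue and on the steric argument given there.

**Retrosynthetic overview**
1. Target 8 ⇐ chelation-controlled cleavage of the 5-OMe of 3,5,7,8,2'-pentamethoxyflavone 7.
2. Ring C of 7 ⇐ cyclodehydration of the 2-methoxy-1,3-diketone 6 ⇐ C-aroylation of ω-methoxyacetophenone 4 with 2-methoxybenzoyl chloride 5; the 3-OMe is carried in from the start.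
3. 4 ⇐ Friedel–Crafts methoxyacetylation and ortho-demethylation of 1,2,3,5-tetramethoxybenzene 1 with methoxyacetyl chloride 2.
4. Ring order: rings A and B are bought intact; ring C (the pyranone) is the only ring formed, in step 2.

**Route**

Step 1
Reactants: 1 1,2,3,5-tetramethoxybenzene + 2 methoxyacetyl chloride
Product: 4 1-(2-hydroxy-3,4,6-trimethoxyphenyl)-2-methoxyethan-1-one, via tetramethoxyphenyl ketone 3 (not isolated)
Conditions: AlCl3 (3 equiv), Et2O, 0 °C → rt, 24 h; then ice, dil. aq. HCl
Reagents that add atoms: methoxyacetyl chloride (compound 2), COCC(Cl)=O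
Why: Friedel–Crafts acylation at C4 (C4 and C6 of 1 are equivalent and the only free positions) is followed in the same pot by AlCl3-mediated, carbonyl-chelation-directed cleavage of the ortho methoxy group squeezed between the acyl group and the 3-OMe, the resulting aluminium phenoxide chelate protecting against a second cleavage; no stereocentre is formed.

Step 2
Reactants: 4 1-(2-hydroxy-3,4,6-trimethoxyphenyl)-2-methoxyethan-1-one + 5 2-methoxybenzoyl chloride
Product: 7 3,5,7,8-tetramethoxy-2-(2-methoxyphenyl)-4H-chromen-4-one, via 1,3-diketone 6 (not isolated)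
Conditions: LiN(SiMe3)2 (3.5 equiv), THF, −78 → −10 °C; 5 (1.05 equiv), −78 °C → rt; aq. HCl quench, extract; crude in AcOH, H2SO4 (cat.), 95 °C, 1 h
Reagents that add atoms: 2-methoxybenzoyl chloride (compound 5), COc1ccccc1C(Cl)=O
Why: Claisen-type C-aroylation of the lithium phenoxide-enolate (any O-aroylated material converges by Baker–Venkataraman acyl shift under the excess base) gives the 1,3-diketone, whose phenol then adds to the aroyl carbonyl and loses water under acid to close the pyranone, erasing the transient racemic CH(OMe) centre.

Step 3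
Reactants: 7 3,5,7,8-tetramethoxy-2-(2-methoxyphenyl)-4H-chromen-4-one
Product: 8 5-hydroxy-3,7,8-trimethoxy-2-(2-methoxyphenyl)-4H-chromen-4-one (5-hydroxy-3,7,8,2'-tetramethoxyflavone)
Conditions: AlCl3 (anhydrous, 5 equiv), MeCN, 60 °C, monitored by TLC; then 2 M aq. HCl, 60 °C, 30 min
Reagents that add atoms: none
Why: Lewis-acid peri-demethylation, in which aluminium bridges C4=O and the 5-OMe in a six-membered chelate so chloride removes only that methyl, and the resulting aluminium 5-phenoxide chelate deactivates the carbonyl towards the 3-OMe while the 7-, 8- and 2'-OMe groups have no chelating partner.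

**Compound list**
1 | 1,2,3,5-tetramethoxybenzene | COc1cc(OC)c(OC)c(OC)c1 | starting material
2 | methoxyacetyl chloride | COCC(Cl)=O | starting material
3 | 2-methoxy-1-(2,3,4,6-tetramethoxyphenyl)ethan-1-one | COCC(=O)c1c(OC)c(OC)c(OC)cc1OC | intermediate
4 | 1-(2-hydroxy-3,4,6-trimethoxyphenyl)-2-methoxyethan-1-one | COCC(=O)c1c(O)c(OC)c(OC)cc1OC | intermediate
5 | 2-methoxybenzoyl chloride | COc1ccccc1C(Cl)=O | starting material
6 | 1-(2-hydroxy-3,4,6-trimethoxyphenyl)-2-methoxy-3-(2-methoxyphenyl)propane-1,3-dione (racemic at C2, in equilibrium with its enol) | COc1ccccc1C(=O)C(OC)C(=O)c1c(O)c(OC)c(OC)cc1OC | intermediate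
7 | 3,5,7,8-tetramethoxy-2-(2-methoxyphenyl)-4H-chromen-4-one | COc1ccccc1-c1oc2c(OC)c(OC)cc(OC)c2c(=O)c1OC | intermediate
8 | 5-hydroxy-3,7,8-trimethoxy-2-(2-methoxyphenyl)-4H-chromen-4-one (achiral) | COc1ccccc1-c1oc2c(OC)c(OC)cc(O)c2c(=O)c1OC | target

**Total step count:** 3. **Longest linear sequence:** 3 steps (1 → 4 → 7 → 8).

**Steps most likely to fail, with fallbacks**

Step 3 (most risky): the 8-OMe, and to a lesser degree the 3-OMe, can be cleaved along with the 5-OMe. The fallback sets out from 7 and comes back at 8. It stops aiming for mono-cleavage: 7 is treated with AlBr3 in MeCN at rt until both the 5- and the 8-methyl are gone, giving 5,8-dihydroxy-3,7-dimethoxy-2-(2-methoxyphenyl)-4H-chromen-4-one F3, kept under N2 because it is a hydroquinone. The free, non-chelated 8-OH is then re-methylated with dimethyl sulfate (1.05 equiv) and K2CO3 in acetone at rt. The 5-OH, locked in a hydrogen bond to C4=O, does not react under these conditions, so the product is 8.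

Step 1: AlCl3 may cleave a second aryl ether or the ω-methoxy group, or the acylation may stall on the complexed arene. The fallback sets out from 1 and comes back at 4. It separates C–C bond formation from demethylation: 1 is lithiated between two methoxy groups (n-BuLi, TMEDA, THF, 0 °C) to give (2,3,4,6-tetramethoxyphenyl)lithium F1. This is acylated at −78 °C with the Weinreb amide N,2-dimethoxy-N-methylacetamide to give ketone 3, now isolated. Ketone 3 is then mono-demethylated with BCl3 (1.1 equiv, CH2Cl2, −78 → 0 °C), again at the methoxy flanked by the carbonyl and the 3-OMe, to give 4.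

Step 2: direct C-aroylation of the hindered α-methoxy enolate may give mixtures of O-acyl, C-acyl and bis-acyl products. The fallback sets out from 4 and comes back at 7. The acyl group is first put on oxygen (5, pyridine, cat. DMAP, 60 °C) to give the isolated ester 2-(2-methoxyacetyl)-3,5,6-trimethoxyphenyl 2-methoxybenzoate F2. A separate intramolecular Baker–Venkataraman shift (powdered KOH, pyridine, 50 °C, then AcOH) moves the acyl group to carbon and gives diketone 6, now isolated. Diketone 6 is cyclised with H2SO4 (cat.) in AcOH at 95 °C to 7.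

**Further compounds**
F1 | step 1 | (2,3,4,6-tetramethoxyphenyl)lithium | [Li]c1c(OC)cc(OC)c(OC)c1OC
F2 | step 2 | 2-(2-methoxyacetyl)-3,5,6-trimethoxyphenyl 2-methoxybenzoate | COCC(=O)c1c(OC(=O)c2ccccc2OC)c(OC)c(OC)cc1OC
F3 | step 3 | 5,8-dihydroxy-3,7-dimethoxy-2-(2-methoxyphenyl)-4H-chromen-4-one | COc1ccccc1-c1oc2c(O)c(OC)cc(O)c2c(=O)c1OC
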